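## The problem

The target is an 11-oxabicyclo[6.2.1]undecane. The numbering used here runs round the ten-membered carbocycle: ring ketone C1, C2, C3, methyl-bearing oxirane carbon C4, oxirane CH C5, lactone carbinol C6, spiro carbon C7, acyloxy carbon C8, methylene C9 and methyl-bearing carbon C10, which is bonded to C1. An ether oxygen joins C7 and C10, so C7–C8–C9–C10–O is an oxolane. A spiro α-methylene-γ-butyrolactone (C7, C11 with its methylene C13, carbonyl C12, O, C6) sits on C7, a cis-oxirane spans C4–C5, and O8 carries a methacrylate.

A synthesis has to close a ten-membered ring that is bridged and carries two fully substituted, oxygenated carbons (C7 and C10). It has to set six stereocentres (4R,5S,6R,7S,8S,10R) that form one contiguous array. That array allows a relay: the oxirane carbon C5 can control C6, C6 can control C7 and later C8, and C7 can control C10 through the bridge.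

The sensitive groups are two Michael acceptors (methylene lactone and methacrylate), an acid-labile trisubstituted oxirane, and β-oxygenated ketones that can undergo retro-aldol or retro-Michael cleavage. The acceptors therefore have to come last, and the oxirane rules out acidic steps.

The enabling feature is at C10. It carries the methyl group, the ring oxygen and the bond to the C1 carbonyl, and it lies β to C8 through C9. With C8 as a ketone and C9=C10 as a double bond, the oxolane becomes a furan-3(2H)-one. Its C10 is then the β-carbon of a vinylogous ester and can accept an acyl radical centred on C1. That one bond closes the carbocycle and creates the C10 stereocentre.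

## Retrosynthesis

**O8–acyl bond.** Target 29 is cut first at the methacrylate ester to give hydroxy lactone 28. The methacrylate is a Michael acceptor and a base-labile ester, so it is best attached when no nucleophile or base is left to meet. The forward reaction is an acylation of one hindered secondary alcohol.

**Lactone (C11–C12 and C12–O6).** Lactone 28 comes from silyl ether 27, and 27 from alkynol 26 by carbonylative ring closure of its but-3-yn-1-ol unit (C6–OH, C7, C11≡C13). This is preferred to α-methylenation of a preformed lactone, which would need a strong base next to the C1 ketone. The precursor 26 lacks both Michael acceptors. The forward step needs O8 blocked, because C8–OH is homopropargylic as well and would compete; hence the silyl ether in 26 and 27.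

**Alkyne (C11≡C13).** Alkynol 26 is traced to aldehyde 24 by a one-carbon homologation that also removes the benzoate of intermediate 25. Aldehyde 24 comes from alcohol 23 and PMB ether 22. C11 therefore travels through the route as a CH2O–PMB group, which is orthogonal to silyl ethers and to the benzoate. The aldehyde is made only when C8 is no longer a ketone and both β-oxygens are capped, so neither retro-Claisen nor retro-aldol cleavage is possible.

**C8–H bond.** Silyl ether 22 and its alcohol 21 lead back to β-hydroxy ketone 20 by an intramolecular hydride transfer from a hemiacetal on O6 (Evans–Tishchenko). An external hydride would most likely pass the smaller CH2O–PMB group and give the wrong C8 epimer. Delivery from O6 must enter on the face where C6 sits and gives 8S. The same step leaves the C1 ketone alone and returns O6 as an ester, which tells the two carbinols apart. Ketone 20 is the desilylated form of diketone 19.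

**C1–C10 bond (key).** Diketone 19 is opened between C1 and C10 to furanone selenoester 18. The cut removes the carbocycle and the C10 stereocentre together and leaves a flat, easily made heterocycle carrying one chain. Cutting C6–C7 or C5–C6 instead would leave the two quaternary centres of the oxolane to be set in an acyclic precursor. The forward step asks a nucleophilic acyl radical to add to a hindered but polarity-matched β-carbon faster than it is reduced.

**Oxirane as spectator.** The C4–C5 oxirane is kept in 18 and 19 rather than a C4=C5 alkene. A late epoxidation would have to pick one face of a cis-cyclodecene without a reliable guide, and in open-chain precursors allylic 1,3-strain would favour the wrong (threo) isomer. Carried from the start, the oxirane comes from a catalytic asymmetric reaction and is the origin of all other stereocentres. The ring that closes in the key step is then the ring of the natural product itself.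

**Furanone and selenoester.** Selenoester 18 comes from methyl ester 16 through carboxylate 17. Furanone 16 comes from α′-hydroxy ynone 14 by amine-mediated closure of the O–C10 bond via amino enone 15. The usual alternative, acid cyclodehydration of a hydroxy diketone, is rejected because of the oxirane and because its Claisen step is incompatible with the ester.

**C8–C9 bond and C7–O bond.** Ynone 14 arises from diol 13, the adduct of a propynyl nucleophile and α-hydroxy aldehyde 12. Aldehyde 12 comes from diol 11, the osmylation product of alkene 10. Osmium attacks anti to the allylic silyloxy group. The alkene CH2 must therefore become C8 and the pre-existing CH2O–PMB must be C11; the opposite assignment would give the C7 epimer.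

**C6–C7 bond.** Alkene 10 is the silyl ether of allylic alcohol 9. Alcohol 9 is cut into epoxy aldehyde 4 and alkenyllithium 8, made from bromide 7, which in turn comes from dibromide 5 and alcohol 6. Felkin–Anh addition anti to the oxirane C–O bond gives the target's C6 configuration.

**Oxirane and ester.** Aldehyde 4 comes from hydroxy ester 3, made by ozonolysis of epoxynerol 2 directly to the methyl ester. Epoxynerol 2 is the Sharpless epoxide of nerol 1. Nerol supplies C1–C6, C15 and the cis relationship at C4–C5.

## Roads not taken

**Alternative 1:** The cut is through C10–C1 and C7–C6 at once, by a furan/oxyallyl (4+3) cycloaddition. In the forward direction, acetal enol silane A3 is ionised by a silyl triflate to an alkoxy-substituted siloxyallyl cation. This adds across the 2- and 5-positions of silyloxyfuran A2 and gives oxabicyclooctenone A1.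
- Merits: both tetrasubstituted oxolane carbons and their cis relation arise in one suprafacial event on an electron-rich furan. The C6 oxygen and a C8 enol ether are delivered at the same time, and the route to A1 is short and convergent.
- Weak points: the seven-membered ring of A1 is not a ring of the target. Its carbonyl carbon stands between C1 and C6 where the target has C2–C5, so the bridge must be cut, four carbons inserted and the ten-membered ring closed afterwards. C1 arrives as CH2 and must be oxidised. Two unsymmetrical partners raise regiochemical and endo/exo questions, and absolute control needs an auxiliary.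
- Comparison: for making the C10 quaternary centre this is the more reliable chemistry, better than a radical attack on a hindered β-carbon. The chosen plan sets against it that its bond formation also closes the carbocycle, that no ring is dismantled, and that all stereocentres derive from one catalytic step.

**Alternative 2:** The cut is at the O–C7 bond of the oxolane and at C11–C12. In allenyl carbinol A5 the C10 hydroxyl would add across the ring to the ring-bound allene terminus under oxidative alkoxycarbonylation with divalent palladium. The alkenylpalladium intermediate would take up CO and give acrylate ester A4.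
- Merits: the oxolane, the C7 centre and all three lactone carbons appear in one late step. The methacrylate is already in place, and the end-game from A4 is shorter than the nine steps needed after the key step here.
- Weak points: A5 is itself a ten-membered carbocycle with a tertiary alcohol, a ketone, an allene and a Z-alkene. The medium-ring problem is moved, not solved. The face of attack at C7 depends on the conformation of a flexible ring. A copper oxidant and chloride meet an electron-rich alkene and a methacrylate. The oxirane would still have to be introduced late.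
- Comparison: in step economy after ring formation it is better. The chosen plan sets against it that ring closure and C10 come from a rigid furanone of known geometry.

**Alternative 3:** The cut is at a C4=C5 double bond, to be epoxidised later. Eleven-membered β-hydroxy sulfone A7 would be halogenated in situ on base-coated alumina and contract by 1,3-elimination and loss of the sulfonyl bridge (Ramberg–Bäcklund) to cyclodecenol A6.
- Merits: ring closure is shifted to an unstrained eleven-membered sulfide formation. The oxolane and its stereocentres are assembled beforehand by open-chain chemistry. The alkene appears exactly where the oxirane is needed.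
- Weak points: the mechanism does not fix the geometry of a trisubstituted alkene, and Z is required. Hydroxide meets a β-hydroxy sulfone that can fragment. The oxirane would then have to be added to A6-type material on a face chosen by ring conformation. A ketal at C1 and further protecting-group changes are needed.
- Comparison: for the ring-closing event itself it is as good or better, since strain is taken up in two stages. The chosen plan sets against it that alkene geometry and oxirane configuration are fixed by nerol and the asymmetric epoxidation before any ring exists.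

Key step: step 13

Remark on the chemistry: the trisubstituted oxirane is assumed to survive the non-acidic conditions chosen for every step after step 1. CIP descriptors at C5, C6 and C7 change along the route only because substituent priorities change; the spatial arrangement does not.

## Route

Step 1
Reactants: 1 nerol
Product: 2 [(2S,3R)-3-methyl-3-(4-methylpent-3-en-1-yl)oxiran-2-yl]methanol
Conditions: Ti(OiPr)4 (cat.), L-(+)-diethyl tartrate (cat.), t-BuOOH, 4 Å MS, CH2Cl2, −20 °C
Reagents that add atoms: tert-butyl hydroperoxide CC(C)(C)OO
Why: Sharpless asymmetric epoxidation; the allylic hydroxyl binds the titanium tartrate, so only the C4=C5 alkene reacts, and the L-(+)-tartrate delivers oxygen to the face that gives the (2S,3R)-oxirane, which is the C4–C5 oxirane of the target.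

Step 2
Reactants: 2 [(2S,3R)-3-methyl-3-(4-methylpent-3-en-1-yl)oxiran-2-yl]methanol
Product: 3 methyl 3-[(2R,3S)-3-(hydroxymethyl)-2-methyloxiran-2-yl]propanoate
Conditions: O3, NaOH, MeOH/CH2Cl2, −78 °C
Reagents that add atoms: ozone [O-][O+]=O; methanol CO
Why: Ozonolysis in basic methanol turns the alkene carbon directly into a methyl ester (the methoxy hydroperoxide loses water and the aldehyde hemiacetal is oxidised by ozone), so the γ,δ-epoxy acid, which would lactonise, is never formed; the primary alcohol is no more oxidisable than the solvent.

Step 3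
Reactants: 3 methyl 3-[(2R,3S)-3-(hydroxymethyl)-2-methyloxiran-2-yl]propanoate
Product: 4 methyl 3-[(2R,3R)-3-formyl-2-methyloxiran-2-yl]propanoate
Conditions: SO3·pyridine, DMSO, Et3N, CH2Cl2, 0 °C
Reagents that add atoms: none
Why: Parikh–Doering oxidation of a 2,3-epoxy alcohol under non-acidic conditions; the oxirane carbon C5 is not deprotonated, so it keeps its configuration, and the aldehyde is used crude.

Step 4
Reactants: 5 2,3-dibromoprop-1-ene; 6 (4-methoxyphenyl)methanol
Product: 7 1-{[(2-bromoprop-2-en-1-yl)oxy]methyl}-4-methoxybenzene
Conditions: NaH, THF, 0 °C to rt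
Reagents that add atoms: none
Why: Williamson ether synthesis; the alkoxide displaces the allylic bromide while the vinylic bromide is inert to substitution.

Step 5
Reactants: 7 1-{[(2-bromoprop-2-en-1-yl)oxy]methyl}-4-methoxybenzene; 4 methyl 3-[(2R,3R)-3-formyl-2-methyloxiran-2-yl]propanoate
Product: 9 methyl 3-[(2R,3S)-3-[(1S)-1-hydroxy-2-{[(4-methoxyphenyl)methoxy]methyl}prop-2-en-1-yl]-2-methyloxiran-2-yl]propanoate, via alkenyllithium 8 (not isolated)
Conditions: t-BuLi (2 equiv), Et2O, −78 °C; then 4, −78 °C
Reagents that add atoms: none
Why: Bromine–lithium exchange gives the 2-lithioallyl ether, which adds to the aldehyde much faster than to the methyl ester at −78 °C. Felkin–Anh addition with the oxirane C–O bond anti to the nucleophile should place the new C6 hydroxyl anti to the oxirane oxygen, as in the target.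

Step 6
Reactants: 9 the C6 allylic alcohol
Product: 10 methyl 3-[(2R,3S)-2-methyl-3-[(1S)-2-{[(4-methoxyphenyl)methoxy]methyl}-1-(triethylsilyloxy)prop-2-en-1-yl]oxiran-2-yl]propanoate
Conditions: Et3SiCl, imidazole, DMAP (cat.), CH2Cl2, 0 °C to rt
Reagents that add atoms: chlorotriethylsilane CC[Si](Cl)(CC)CC
Why: Standard silylation with the chloride, not the triflate, to spare the oxirane. The TES ether keeps O6 out of the later furanone closure and can be removed beside the PMB ether.

Step 7
Reactants: 10 the C6 TES ether
Product: 11 methyl 3-[(2R,3S)-3-[(1R,2R)-2,3-dihydroxy-2-{[(4-methoxyphenyl)methoxy]methyl}-1-(triethylsilyloxy)propyl]-2-methyloxiran-2-yl]propanoate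
Conditions: OsO4 (cat.), N-methylmorpholine N-oxide, acetone/H2O, rt
Reagents that add atoms: N-methylmorpholine N-oxide C[N+]1([O-])CCOCC1; water O
Why: Catalytic osmylation of the only alkene. By the empirical rule for allylic ethers the reagent attacks the face anti to the C6 silyloxy group, which sets the C7 hydroxyl anti to O6 along the C8–C7–C6–C5 chain, the arrangement of the target.

Step 8
Reactants: 11 the C7,C8 diol
Product: 12 methyl 3-[(2R,3S)-3-[(1R,2R)-2-hydroxy-2-{[(4-methoxyphenyl)methoxy]methyl}-3-oxo-1-(triethylsilyloxy)propyl]-2-methyloxiran-2-yl]propanoate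
Conditions: SO3·pyridine, DMSO, Et3N, CH2Cl2, 0 °C
Reagents that add atoms: none
Why: Parikh–Doering oxidation takes the primary alcohol to the aldehyde without glycol cleavage; the tertiary alcohol cannot be oxidised and C7 has no hydrogen to lose.

Step 9
Reactants: 12 the α-hydroxy aldehyde
Product: 13 methyl 3-[(2R,3S)-3-[(1R,2S)-2,3-dihydroxy-2-{[(4-methoxyphenyl)methoxy]methyl}-1-(triethylsilyloxy)hex-4-yn-1-yl]-2-methyloxiran-2-yl]propanoate (both C8 epimers)
Conditions: CH3C≡CMgBr (3 equiv), THF, −78 to −20 °C
Reagents that add atoms: 1-propynylmagnesium bromide CC#C[Mg]Br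
Why: Alkynyl Grignard addition to the aldehyde; one equivalent is consumed by the tertiary hydroxyl, and alkynylmagnesium halides leave the methyl ester and the oxirane alone at this temperature. The C8 carbinol is oxidised next, so its configuration does not matter.

Step 10
Reactants: 13 the propargylic diol
Product: 14 methyl 3-[(2R,3S)-3-[(1R,2R)-2-hydroxy-2-{[(4-methoxyphenyl)methoxy]methyl}-3-oxo-1-(triethylsilyloxy)hex-4-yn-1-yl]-2-methyloxiran-2-yl]propanoate
Conditions: IBX, DMSO, rt
Reagents that add atoms: none
Why: IBX oxidises the secondary alcohol of a 1,2-diol to the ketone without C–C cleavage; the tertiary hydroxyl stays.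

Step 11
Reactants: 14 the α′-hydroxy ynone
Product: 16 methyl 3-[(2R,3S)-3-[(R)-[(2R)-2-{[(4-methoxyphenyl)methoxy]methyl}-5-methyl-3-oxo-2,3-dihydrofuran-2-yl](triethylsilyloxy)methyl]-2-methyloxiran-2-yl]propanoate, via amino enone 15 (not isolated)
Conditions: Et2NH, EtOH, rt; then AcOH, THF/H2O, rt
Reagents that add atoms: none
Why: Conjugate addition of the amine gives the β-amino enone, whose tertiary hydroxyl displaces the amine by addition–elimination at C10. This is the standard furan-3(2H)-one synthesis from α′-hydroxy ynones; C7 is untouched.

Step 12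
Reactants: 16 the furanone methyl ester
Product: 18 Se-phenyl 3-[(2R,3S)-3-[(R)-[(2R)-2-{[(4-methoxyphenyl)methoxy]methyl}-5-methyl-3-oxo-2,3-dihydrofuran-2-yl](triethylsilyloxy)methyl]-2-methyloxiran-2-yl]propaneselenoate, via potassium carboxylate 17 (not isolated)
Conditions: KOSiMe3, THF, 0 °C to rt; then n-Bu3P, N-(phenylseleno)phthalimide, CH2Cl2, −20 °C to rt
Reagents that add atoms: N-(phenylseleno)phthalimide O=C1N([Se]c2ccccc2)C(=O)c2ccccc12
Why: Silanolate demethylation gives the anhydrous carboxylate. This attacks the selenophosphonium ion to form an acyloxyphosphonium salt, which phenylselenolate converts to the selenoester (phosphine-mediated selenoesterification). The free γ,δ-epoxy acid is never present.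

Step 13
Reactants: 18 the furanone selenoester
Product: 19 (4R,5S,6R,7R,10R)-4,5:7,10-diepoxy-7-{[(4-methoxyphenyl)methoxy]methyl}-4,10-dimethyl-6-(triethylsilyloxy)cyclodecane-1,8-dione
Conditions: (Me3Si)3SiH (2 equiv), AIBN (0.3 equiv), benzene, 80 °C, syringe-pump addition over 10 h to 1 mM
Reagents that add atoms: none
Why: The silyl radical abstracts the phenylseleno group from 18; the acyl radical at C1 adds to C10, the β-carbon of the vinylogous ester, and the resulting C9 radical next to the C8 ketone takes hydrogen from the silane, which carries the chain. The closest known reactions are acyl radical macrocyclisations onto enones and radical additions to β-alkoxy enones and β-alkoxy acrylates. The closure is 10-endo-trig for the carbocycle (9-exo if counted through the ring oxygen) and forms the C1–C10 bond only. The new stereocentre C10 is controlled by the tether: the chain hangs from C7 on one face of the flat furanone and can reach C10 only from that face, so C1 and C6 end up cis across the oxygen bridge (10R). The step needs cyclisation to beat hydrogen transfer to the acyl radical and decarbonylation; the slow-reacting silane, slow addition and high dilution serve this, and a primary acyl radical loses CO slowly. Regioselectivity follows from polarity: the nucleophilic acyl radical attacks the electron-poor C10, not C9. The cis-oxirane holds the chain bent, which brings C1 near C10.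

Step 14
Reactants: 19 the oxa-bridged diketone
Product: 20 (4R,5S,6R,7R,10R)-4,5:7,10-diepoxy-6-hydroxy-7-{[(4-methoxyphenyl)methoxy]methyl}-4,10-dimethylcyclodecane-1,8-dione
Conditions: HF·pyridine, pyridine, THF, 0 °C
Reagents that add atoms: none
Why: Buffered fluoride cleaves the triethylsilyl ether; PMB ether, oxirane and ketones are stable, and the non-basic medium avoids retro-aldol cleavage of the β-hydroxy ketone.

Step 15
Reactants: 20 the C6 hydroxy diketone
Product: 21 (4R,5S,6R,7S,8S,10R)-4,5:7,10-diepoxy-8-hydroxy-7-{[(4-methoxyphenyl)methoxy]methyl}-4,10-dimethyl-1-oxocyclodecan-6-yl benzoate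
Conditions: SmI2 (cat., premixed with PhCHO), PhCHO, THF, −10 °C
Reagents that add atoms: benzaldehyde O=Cc1ccccc1
Why: Evans–Tishchenko reduction. The C6 hydroxyl forms a samarium-bound hemiacetal with the aldehyde and passes its hydride to the C8 ketone through a six-membered transition state, so hydride enters on the face where C6 sits and the C8 hydroxyl ends trans to C6 (8S). Only the β-hydroxy ketone reacts, and O6 emerges as a benzoate, which tells the two carbinols apart.

Step 16
Reactants: 21 the C8 alcohol
Product: 22 (4R,5S,6R,7R,8S,10R)-4,5:7,10-diepoxy-7-{[(4-methoxyphenyl)methoxy]methyl}-4,10-dimethyl-1-oxo-8-(triethylsilyloxy)cyclodecan-6-yl benzoate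
Conditions: Et3SiCl, imidazole, DMAP (cat.), DMF, rt
Reagents that add atoms: chlorotriethylsilane CC[Si](Cl)(CC)CC
Why: Silylation of the C8 hydroxyl, which must be masked because it is homopropargylic to the coming alkyne just as the C6 hydroxyl is.

Step 17
Reactants: 22 the PMB ether
Product: 23 (4R,5S,6R,7R,8S,10R)-4,5:7,10-diepoxy-7-(hydroxymethyl)-4,10-dimethyl-1-oxo-8-(triethylsilyloxy)cyclodecan-6-yl benzoate
Conditions: DDQ, CH2Cl2/pH 7 buffer, 0 °C to rt
Reagents that add atoms: none
Why: Oxidative PMB cleavage (benzylic hydride abstraction, then hydrolysis of the oxocarbenium ion); silyl ether, benzoate, ketone and oxirane are not affected.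

Step 18
Reactants: 23 the C11 alcohol
Product: 24 (4R,5S,6R,7R,8S,10R)-4,5:7,10-diepoxy-7-formyl-4,10-dimethyl-1-oxo-8-(triethylsilyloxy)cyclodecan-6-yl benzoate
Conditions: Dess–Martin periodinane, NaHCO3, CH2Cl2, rt
Reagents that add atoms: none
Why: Dess–Martin oxidation of a neopentyl primary alcohol; the aldehyde has no α-hydrogen and both β-oxygens are capped, so it can neither epimerise nor fragment.

Step 19
Reactants: 24 the C11 aldehyde
Product: 26 (4R,5S,6R,7R,8S,10R)-4,5:7,10-diepoxy-7-ethynyl-6-hydroxy-4,10-dimethyl-8-(triethylsilyloxy)cyclodecan-1-one, via alkyne benzoate 25 (not isolated)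
Conditions: dimethyl (1-diazo-2-oxopropyl)phosphonate, K2CO3, MeOH, 0 °C to rt; then more K2CO3, rt
Reagents that add atoms: dimethyl (1-diazo-2-oxopropyl)phosphonate CC(=O)C(=[N+]=[N-])P(=O)(OC)OC
Why: Seyferth–Gilbert homologation with the Ohira–Bestmann reagent. The diazomethylphosphonate anion adds to the aldehyde, and loss of phosphate and nitrogen with a 1,2-shift gives the terminal alkyne. The same methanolic carbonate then removes the benzoate, which has served its purpose once the aldehyde is gone; the hindered C1 ketone does not react.

Step 20
Reactants: 26 the alkynol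
Product: 27 the spiro α-methylene-γ-butyrolactone with O8 as triethylsilyl ether, (4R,5S,6R,7R,8S,10R)
Conditions: PdI2 (cat.), n-Bu3P (cat.), CO (1 atm), MeCN, 70 °C
Reagents that add atoms: carbon monoxide [C-]#[O+]
Why: Palladium-catalysed cyclocarbonylation of a but-3-yn-1-ol. O6 and CO form an alkoxycarbonylpalladium species that adds syn across the alkyne, and protonolysis of the alkenylpalladium releases the methylene lactone. A tin-free catalyst is chosen to spare the oxirane, and with O8 silylated only the C6 hydroxyl can cyclise.

Step 21
Reactants: 27 the silylated lactone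
Product: 28 the spiro α-methylene-γ-butyrolactone with free C8 hydroxyl, (4R,5S,6R,7S,8S,10R)
Conditions: HF·pyridine, pyridine, THF, 0 °C to rt
Reagents that add atoms: none
Why: Buffered fluoride desilylation; no nucleophilic base is present that could add to the methylene lactone.

Step 22
Reactants: 28 the hydroxy lactone
Product: 29 the target, (4R,5S,6R,7S,8S,10R)
Conditions: methacrylic anhydride, Et3N, DMAP (cat.), CH2Cl2, 0 °C to rt
Reagents that add atoms: methacrylic anhydride CC(=C)C(=O)OC(=O)C(C)=C
Why: DMAP-catalysed acylation of the one remaining hydroxyl; it is placed last so the methacrylate meets no base or nucleophile.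

## Compound list

1 | nerol, (2Z)-3,7-dimethylocta-2,6-dien-1-ol | CC(C)=CCC/C(C)=C\CO | starting material
2 | [(2S,3R)-3-methyl-3-(4-methylpent-3-en-1-yl)oxiran-2-yl]methanol | OC[C@@H]1O[C@]1(C)CCC=C(C)C | intermediate
3 | methyl 3-[(2R,3S)-3-(hydroxymethyl)-2-methyloxiran-2-yl]propanoate | OC[C@@H]1O[C@]1(C)CCC(=O)OC | intermediate
4 | methyl 3-[(2R,3R)-3-formyl-2-methyloxiran-2-yl]propanoate | O=C[C@@H]1O[C@]1(C)CCC(=O)OC | intermediate
5 | 2,3-dibromoprop-1-ene | C=C(Br)CBr | starting material
6 | (4-methoxyphenyl)methanol | COc1ccc(CO)cc1 | starting material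
7 | 1-{[(2-bromoprop-2-en-1-yl)oxy]methyl}-4-methoxybenzene | C=C(Br)COCc1ccc(OC)cc1 | intermediate
8 | {3-[(4-methoxyphenyl)methoxy]prop-1-en-2-yl}lithium (formed in situ) | [Li]C(=C)COCc1ccc(OC)cc1 | intermediate
9 | C6 allylic alcohol (4R,5S,6S) | C=C(COCc1ccc(OC)cc1)[C@H](O)[C@@H]2O[C@]2(C)CCC(=O)OC | intermediate
10 | C6 triethylsilyl ether (4R,5S,6S) | C=C(COCc1ccc(OC)cc1)[C@H](O[Si](CC)(CC)CC)[C@@H]2O[C@]2(C)CCC(=O)OC | intermediate
11 | C7,C8 diol (4R,5S,6R,7R) | OC[C@@](O)(COCc1ccc(OC)cc1)[C@H](O[Si](CC)(CC)CC)[C@@H]2O[C@]2(C)CCC(=O)OC | intermediate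
12 | α-hydroxy aldehyde (4R,5S,6R,7R) | O=C[C@@](O)(COCc1ccc(OC)cc1)[C@H](O[Si](CC)(CC)CC)[C@@H]2O[C@]2(C)CCC(=O)OC | intermediate
13 | propargylic diol (4R,5S,6R,7S; both C8 epimers) | CC#CC(O)[C@@](O)(COCc1ccc(OC)cc1)[C@H](O[Si](CC)(CC)CC)[C@@H]2O[C@]2(C)CCC(=O)OC | intermediate
14 | α′-hydroxy ynone (4R,5S,6R,7R) | CC#CC(=O)[C@@](O)(COCc1ccc(OC)cc1)[C@H](O[Si](CC)(CC)CC)[C@@H]2O[C@]2(C)CCC(=O)OC | intermediate
15 | β-(diethylamino) enone (formed in situ) | CCN(CC)C(C)=CC(=O)[C@@](O)(COCc1ccc(OC)cc1)[C@H](O[Si](CC)(CC)CC)[C@@H]2O[C@]2(C)CCC(=O)OC | intermediate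
16 | furanone methyl ester (4R,5S,6R,7R) | CC1=CC(=O)[C@@](COCc2ccc(OC)cc2)([C@H](O[Si](CC)(CC)CC)[C@@H]3O[C@]3(C)CCC(=O)OC)O1 | intermediate
17 | potassium carboxylate of 16 (formed in situ) | CC1=CC(=O)[C@@](COCc2ccc(OC)cc2)([C@H](O[Si](CC)(CC)CC)[C@@H]3O[C@]3(C)CCC(=O)[O-])O1.[K+] | intermediate
18 | furanone Se-phenyl selenoester (4R,5S,6R,7R) | CC1=CC(=O)[C@@](COCc2ccc(OC)cc2)([C@H](O[Si](CC)(CC)CC)[C@@H]3O[C@]3(C)CCC(=O)[Se]c4ccccc4)O1 | intermediate
19 | oxa-bridged epoxy cyclodecane-1,8-dione, O6 triethylsilyl, C11 PMB ether (4R,5S,6R,7R,10R) | O=C1C[C@@]2(C)O[C@]1(COCc3ccc(OC)cc3)[C@H](O[Si](CC)(CC)CC)[C@@H]4O[C@]4(C)CCC2=O | intermediate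
20 | C6 hydroxy diketone (4R,5S,6R,7R,10R) | O=C1C[C@@]2(C)O[C@]1(COCc3ccc(OC)cc3)[C@H](O)[C@@H]4O[C@]4(C)CCC2=O | intermediate
21 | C8 alcohol, C6 benzoate (4R,5S,6R,7S,8S,10R) | O[C@H]1C[C@@]2(C)O[C@]1(COCc3ccc(OC)cc3)[C@H](OC(=O)c5ccccc5)[C@@H]4O[C@]4(C)CCC2=O | intermediate
22 | C8 triethylsilyl ether, C6 benzoate, C11 PMB ether (4R,5S,6R,7R,8S,10R) | CC[Si](CC)(CC)O[C@H]1C[C@@]2(C)O[C@]1(COCc3ccc(OC)cc3)[C@H](OC(=O)c5ccccc5)[C@@H]4O[C@]4(C)CCC2=O | intermediate
23 | C11 primary alcohol (4R,5S,6R,7R,8S,10R) | CC[Si](CC)(CC)O[C@H]1C[C@@]2(C)O[C@]1(CO)[C@H](OC(=O)c3ccccc3)[C@@H]4O[C@]4(C)CCC2=O | intermediate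
24 | C11 aldehyde (4R,5S,6R,7R,8S,10R) | CC[Si](CC)(CC)O[C@H]1C[C@@]2(C)O[C@]1(C=O)[C@H](OC(=O)c3ccccc3)[C@@H]4O[C@]4(C)CCC2=O | intermediate
25 | C7 ethynyl C6 benzoate (formed in situ) | CC[Si](CC)(CC)O[C@H]1C[C@@]2(C)O[C@]1(C#C)[C@H](OC(=O)c3ccccc3)[C@@H]4O[C@]4(C)CCC2=O | intermediate
26 | C7 ethynyl C6 alcohol (4R,5S,6R,7R,8S,10R) | CC[Si](CC)(CC)O[C@H]1C[C@@]2(C)O[C@]1(C#C)[C@H](O)[C@@H]3O[C@]3(C)CCC2=O | intermediate
27 | spiro α-methylene lactone, O8 triethylsilyl (4R,5S,6R,7R,8S,10R) | CC[Si](CC)(CC)O[C@H]1C[C@@]2(C)O[C@@]13C(=C)C(=O)O[C@@H]3[C@@H]4O[C@]4(C)CCC2=O | intermediate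
28 | spiro α-methylene lactone, C8 alcohol (4R,5S,6R,7S,8S,10R) | O[C@H]1C[C@@]2(C)O[C@@]13C(=C)C(=O)O[C@@H]3[C@@H]4O[C@]4(C)CCC2=O | intermediate
29 | CNP0241021.1, the C8 methacrylate (4R,5S,6R,7S,8S,10R) | C=C(C)C(=O)O[C@H]1C[C@@]2(C)O[C@@]13C(=C)C(=O)O[C@@H]3[C@@H]1O[C@]1(C)CCC2=O | target

## Step count and risks

Total: 22 steps. Longest linear sequence: 21 steps (steps 1–3 and 5–22, from nerol).

**Step 13 (key step).** The most likely failure is that hydrogen transfer to the acyl radical, or loss of CO, outruns a slow closure, because C10 is fully substituted and its ring oxygen lowers its electrophilicity; intermolecular addition would give oligomers. Fallback, from 18 back to 19: reduce the selenoester with Bu3SnH and AIBN at normal concentration to the aldehyde F1. Treat F1 with SmI2 and methanol in THF at high dilution, so that the C1 ketyl adds to C10 in a reductive aldehyde/β-alkoxy-enone coupling and gives the hydroxy ketone F2 under the same tether control. Oxidise F2 with Dess–Martin periodinane to 19.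

**Step 12.** Possible failures are opening of the oxirane by the neighbouring carboxyl group or by selenolate, attack of silanolate on the furanone, and loss of the triethylsilyl group. Fallback, from 17 back to 18: convert the carboxylate with isobutyl chloroformate and N-methylmorpholine at −20 °C into the mixed anhydride F3, and add PhSeNa (from PhSeSePh and NaBH4) at low temperature; acyl transfer is then much faster than any attack on the oxirane.

**Step 15.** The hydride transfer may stall at the ring ketone beside the quaternary C7, divalent samarium may attack the α-oxygenated C1 ketone, and the benzoate may migrate from O6 to O8. Fallback, from 20 back to 22: reduce with Me4NBH(OAc)3 in MeCN/AcOH at −30 °C (Saksena–Evans, the same internal delivery from O6) to the diol F4. Silylate the less hindered C8 hydroxyl with one equivalent of Et3SiCl and imidazole at −20 °C to the mono-silyl ether F5. Benzoylate O6 with benzoyl chloride, pyridine and DMAP to reach 22.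

**Step 20.** The alkyne sits on a quaternary carbon, so insertion may be slow and alkyne oligomerisation or oxirane opening at 70 °C may take over. Fallback, from 26 back to 27: α-selective hydrostannation with Bu3SnH and Mo(CO)3(CNtBu)3 gives the alkenylstannane F6. Iodine gives the 2-iodoalkene F7. Pd(PPh3)4, CO and Et3N then close the lactone by carbonylative esterification of the alkenyl iodide with the C6 hydroxyl.

**Step 7.** Facial selectivity may be poor, because a 1,1-disubstituted alkene has no cis substituent to hold the allylic centre in one conformation. Fallback, from 10 back to 12: ozonolysis with PPh3 work-up gives the ketone F8. Vinylmagnesium bromide at −78 °C should add under Felkin–Anh control (silyloxy group anti) to give the tertiary vinyl carbinol F9 with the same C7 configuration. A second ozonolysis gives aldehyde 12 directly.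

**Step 5.** Coordination of lithium to the oxirane oxygen may erode the anti selectivity, and some reagent may attack the ester. Fallback, from the C6 epimer mixture of 9 back to 9: oxidise with Dess–Martin periodinane to the epoxy enone F10 and reduce with Zn(BH4)2 in Et2O at −30 °C; this reduction of α,β-epoxy ketones is anti-selective and returns the required epimer of 9.

## Further compounds

F1 | step 13 | furanone aldehyde (C1 aldehyde in place of the selenoester) | CC1=CC(=O)[C@@](COCc2ccc(OC)cc2)([C@H](O[Si](CC)(CC)CC)[C@@H]3O[C@]3(C)CCC=O)O1
F2 | step 13 | C1 hydroxy C8 ketone of the oxa-bridged ring (C1 carbinol as formed) | O=C1C[C@@]2(C)O[C@]1(COCc3ccc(OC)cc3)[C@H](O[Si](CC)(CC)CC)[C@@H]4O[C@]4(C)CCC2O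
F3 | step 12 | isobutyl carbonic mixed anhydride of the furanone acid | CC1=CC(=O)[C@@](COCc2ccc(OC)cc2)([C@H](O[Si](CC)(CC)CC)[C@@H]3O[C@]3(C)CCC(=O)OC(=O)OCC(C)C)O1
F4 | step 15 | C6,C8 diol | O[C@H]1C[C@@]2(C)O[C@]1(COCc3ccc(OC)cc3)[C@H](O)[C@@H]4O[C@]4(C)CCC2=O
F5 | step 15 | C8 triethylsilyl ether with free C6 hydroxyl | CC[Si](CC)(CC)O[C@H]1C[C@@]2(C)O[C@]1(COCc3ccc(OC)cc3)[C@H](O)[C@@H]4O[C@]4(C)CCC2=O
F6 | step 20 | C11 tributylstannyl alkene | CC[Si](CC)(CC)O[C@H]1C[C@@]2(C)O[C@]1(C(=C)[Sn](CCCC)(CCCC)CCCC)[C@H](O)[C@@H]3O[C@]3(C)CCC2=O
F7 | step 20 | C11 iodoalkene | CC[Si](CC)(CC)O[C@H]1C[C@@]2(C)O[C@]1(C(=C)I)[C@H](O)[C@@H]3O[C@]3(C)CCC2=O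
F8 | step 7 | C7 ketone | O=C(COCc1ccc(OC)cc1)[C@H](O[Si](CC)(CC)CC)[C@@H]2O[C@]2(C)CCC(=O)OC
F9 | step 7 | C7 tertiary vinyl carbinol | C=C[C@@](O)(COCc1ccc(OC)cc1)[C@H](O[Si](CC)(CC)CC)[C@@H]2O[C@]2(C)CCC(=O)OC
F10 | step 5 | C6 epoxy enone | C=C(COCc1ccc(OC)cc1)C(=O)[C@@H]2O[C@]2(C)CCC(=O)OC
A1 | alternative 1 | alkoxy oxabicyclooctenone | COC(=O)[C@]12O[C@](C)(C=C1O[Si](C(C)C)(C(C)C)C(C)C)CC(=O)[C@H]2OCc3ccc(OC)cc3
A2 | alternative 1 | methyl 5-methyl-3-(triisopropylsilyloxy)furan-2-carboxylate | COC(=O)c1oc(C)cc1O[Si](C(C)C)(C(C)C)C(C)C
A3 | alternative 1 | 3-methoxy-3-[(4-methoxyphenyl)methoxy]-2-(trimethylsilyloxy)prop-1-ene | C=C(O[Si](C)(C)C)C(OC)OCc1ccc(OC)cc1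
A4 | alternative 2 | oxa-bridged acrylate ester | C=C(C)C(=O)O[C@H]1C[C@@]2(C)O[C@]1(C(=C)C(=O)OC)[C@H](O[Si](CC)(CC)CC)/C=C(/C)CCC2=O
A5 | alternative 2 | ten-membered allenyl carbinol | C=C(C)C(=O)O[C@H]1C[C@@](C)(O)C(=O)CC/C(C)=C\[C@@H](O[Si](CC)(CC)CC)C1=C=C
A6 | alternative 3 | oxa-bridged cyclodecenol | CC(C)(C)[Si](C)(C)O[C@H]1C[C@@]2(C)O[C@]1(C(=C)COCc3ccc(OC)cc3)[C@H](O)/C=C(/C)CCC23OCCO3
A7 | alternative 3 | eleven-membered β-hydroxy sulfone | CC(C)(C)[Si](C)(C)O[C@H]1C[C@@]2(C)O[C@]1(C(=C)COCc3ccc(OC)cc3)[C@H](O)CS(=O)(=O)C(C)CCC23OCCO3
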